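## Retrosynthetic overview

- The target is the (R)-α-aryloxy ketone. The last disconnection is one O–Me bond, which leads back to the ortho-phenol ketone; the methylation is done under neutral conditions to protect the α-stereocentre.
- The aryl–C(=O) bond is cut next. This gives 3,4,5-trimethoxyphenylmagnesium bromide and a chiral 3-methyl-1,4-benzodioxin-2-one, an activated aryl lactone that already holds the C–O bond and the stereocentre.
- The lactone comes from an alkaloid-catalysed hetero-[4+2] reaction. The partners are a methylketene enolate (from propionyl chloride) and 5-allyl-3-methoxy-o-benzoquinone. This step re-aromatises the ring and sets (R).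
- The o-quinone comes from oxidative dearomatisation of eugenol, which also installs the missing ring oxygen.
- Both benzene rings are bought. The only ring formed is the temporary dioxinone, made in step 2 and opened in step 3.

Assumption: benzoylquinidine is taken to deliver the (R)-lactone, by analogy with α-heterofunctionalisations of ketene enolates by this catalyst family. The sense is checked on the first run. If it is opposite, the pseudoenantiomer benzoylquinine is used with no other change.

## Route

**Step 1**
Reactants: 1 eugenol (4-allyl-2-methoxyphenol)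
Product: 2 5-allyl-3-methoxycyclohexa-3,5-diene-1,2-dione (5-allyl-3-methoxy-o-benzoquinone)
Conditions: (KSO3)2NO (2.5 equiv), KH2PO4 buffer (pH about 6), cat. Aliquat 336, H2O/CH2Cl2, 0 °C, 30 min; dry the organic layer cold and use at once
Reagents that add atoms: Fremy's salt (potassium nitrosodisulfonate), [K+].[K+].[O]N(S(=O)(=O)[O-])S(=O)(=O)[O-]
Why: In this Teuber oxidation one equivalent of the nitroxyl abstracts the phenolic H and a second transfers oxygen to the only free ortho carbon (para is blocked by allyl), so the arene becomes an o-quinone, and the 3-OMe group stabilises it as a vinylogous ester.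

**Step 2**
Reactants: 2 5-allyl-3-methoxy-o-benzoquinone; 3 propionyl chloride
Product: 5 (3R)-5-methoxy-3-methyl-7-(prop-2-enyl)-2,3-dihydro-1,4-benzodioxin-2-one, via methylketene 4 (not isolated)
Conditions: benzoylquinidine (10 mol%), Sc(OTf)3 (10 mol%), iPr2NEt (1.1 equiv, syringe pump, added last), THF/toluene, −78 °C
Reagents that add atoms: none
Why: Proposed new method: the alkaloid binds 4 as a face-shielded Z-enolate whose α-carbon attacks the oxygen of the Sc-chelated C2 carbonyl, which is the more electron-poor one because C1=O is the vinylogous ester, and the better-stabilised C1 phenoxide then closes on the acylammonium to release the catalyst and re-aromatise, so the open enolate face fixes (R); the closest known reaction type is the cinchona-catalysed enantioselective [4+2] cycloaddition of ketene enolates with electron-poor o-quinones such as o-chloranil.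

**Step 3**
Reactants: 5 (3R)-lactone; 6 5-bromo-1,2,3-trimethoxybenzene
Product: 8 (2R)-2-(4-allyl-2-hydroxy-6-methoxyphenoxy)-1-(3,4,5-trimethoxyphenyl)propan-1-one, via aryl Grignard 7 (not isolated)
Conditions: 6, Mg, cat. I2, THF, reflux, titrate; add 7 (1.05 equiv) dropwise to 5, THF/toluene, −78 °C; quench with AcOH/THF at −78 °C
Reagents that add atoms: none
Why: This is a Grignard acyl substitution in which the phenolic α-oxy lactone is far more electrophilic than the electron-rich, α-branched, Mg-chelated aryl ketone it releases, so addition stops at the ketone, and low temperature with a cold acid quench keeps the existing stereocentre intact.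

**Step 4**
Reactants: 8 (2R)-phenol ketone
Product: 9 (2R)-2-(4-allyl-2,6-dimethoxyphenoxy)-1-(3,4,5-trimethoxyphenyl)propan-1-one (target)
Conditions: MeOH (3 equiv), PPh3, DIAD (1.3 equiv each), THF, 0 °C to rt
Reagents that add atoms: methanol, CO
Why: This Mitsunobu etherification methylates only the acidic phenol, draining any cyclic hemiketal form through the open tautomer, and it runs without free base, so the enolisable (R)-centre is not touched.

## Compound list

1 | eugenol | C=CCc1ccc(O)c(OC)c1 | starting material
2 | 5-allyl-3-methoxycyclohexa-3,5-diene-1,2-dione | C=CCC1=CC(=O)C(=O)C(OC)=C1 | intermediate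
3 | propionyl chloride | CCC(=O)Cl | starting material
4 | methylketene | CC=C=O | intermediate (not isolated)
5 | (3R)-5-methoxy-3-methyl-7-(prop-2-enyl)-2,3-dihydro-1,4-benzodioxin-2-one | C=CCc1cc(OC)c2O[C@H](C)C(=O)Oc2c1 | intermediate
6 | 5-bromo-1,2,3-trimethoxybenzene | COc1cc(Br)cc(OC)c1OC | starting material
7 | 3,4,5-trimethoxyphenylmagnesium bromide | COc1cc([Mg]Br)cc(OC)c1OC | intermediate (not isolated)
8 | (2R)-2-(4-allyl-2-hydroxy-6-methoxyphenoxy)-1-(3,4,5-trimethoxyphenyl)propan-1-one | C=CCc1cc(O)c(O[C@H](C)C(=O)c2cc(OC)c(OC)c(OC)c2)c(OC)c1 | intermediate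
9 | (2R)-2-(4-allyl-2,6-dimethoxyphenoxy)-1-(3,4,5-trimethoxyphenyl)propan-1-one | C=CCc1cc(OC)c(O[C@H](C)C(=O)c2cc(OC)c(OC)c(OC)c2)c(OC)c1 | target

Total step count: 4. Longest linear sequence: 4 (1 → 2 → 5 → 8 → 9).

## Steps most likely to fail

**Step 2.** The quinone is much less electrophilic than o-chloranil. Methylketene dimerisation, C-attack on the quinone, and amine-induced tautomerisation of 2 to a quinone methide all compete.
- The fallback sets out from 1 and comes back at 5. It gives up the quinone and takes the stereocentre from the chiral pool.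
- Ortho-formylation of 1 (MgCl2, Et3N, paraformaldehyde, MeCN, reflux) gives 5-allyl-2-hydroxy-3-methoxybenzaldehyde F1.
- Mitsunobu reaction with ethyl (S)-lactate (PPh3, DIAD) proceeds with inversion to give ethyl (2R)-2-(4-allyl-2-formyl-6-methoxyphenoxy)propanoate F2.
- Baeyer–Villiger oxidation of the electron-rich aldehyde (mCPBA, 1.1 equiv, CH2Cl2, 0 °C) gives ethyl (2R)-2-[4-allyl-2-(formyloxy)-6-methoxyphenoxy]propanoate F3.
- Catalytic TsOH in hot toluene closes F3 to lactone 5.

**Step 3.** The risks are a second addition to the ketone and enolisation or racemisation of the lactone by the Grignard reagent.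
- The fallback sets out from 5 and comes back at 9.
- The lactone is opened with MeNH(OMe)·HCl and iPrMgCl (THF, −20 °C) to give (2R)-2-(4-allyl-2-hydroxy-6-methoxyphenoxy)-N-methoxy-N-methylpropanamide F4.
- Mitsunobu methylation as in step 4 gives (2R)-2-(4-allyl-2,6-dimethoxyphenoxy)-N-methoxy-N-methylpropanamide F5.
- The chelated Weinreb amide takes exactly one equivalent of 7 (THF, −20 °C) and gives 9 directly.

**Step 1.** The allyl-bearing o-quinone may tautomerise to a vinyl quinone methide or dimerise before it can be used.
- The fallback sets out from 3 and comes back at 5. It postpones the allyl group.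
- Bought 4-bromo-2-methoxyphenol F6 is oxidised with Fremy's salt to 5-bromo-3-methoxycyclohexa-3,5-diene-1,2-dione F7, which cannot tautomerise and is more electrophilic.
- F7 reacts with 3 under the step 2 conditions to give (3R)-7-bromo-5-methoxy-3-methyl-2,3-dihydro-1,4-benzodioxin-2-one F8.
- Neutral Stille coupling (allyltributylstannane, Pd(PPh3)4, toluene, 90 °C) converts F8 into 5.

## Further compounds

F1 | step 2 | 5-allyl-2-hydroxy-3-methoxybenzaldehyde | C=CCc1cc(C=O)c(O)c(OC)c1
F2 | step 2 | ethyl (2R)-2-(4-allyl-2-formyl-6-methoxyphenoxy)propanoate | C=CCc1cc(C=O)c(O[C@H](C)C(=O)OCC)c(OC)c1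
F3 | step 2 | ethyl (2R)-2-[4-allyl-2-(formyloxy)-6-methoxyphenoxy]propanoate | C=CCc1cc(OC=O)c(O[C@H](C)C(=O)OCC)c(OC)c1
F4 | step 3 | (2R)-2-(4-allyl-2-hydroxy-6-methoxyphenoxy)-N-methoxy-N-methylpropanamide | C=CCc1cc(O)c(O[C@H](C)C(=O)N(C)OC)c(OC)c1
F5 | step 3 | (2R)-2-(4-allyl-2,6-dimethoxyphenoxy)-N-methoxy-N-methylpropanamide | C=CCc1cc(OC)c(O[C@H](C)C(=O)N(C)OC)c(OC)c1
F6 | step 1 | 4-bromo-2-methoxyphenol (bought) | COc1cc(Br)ccc1O
F7 | step 1 | 5-bromo-3-methoxycyclohexa-3,5-diene-1,2-dione | COC1=CC(Br)=CC(=O)C1=O
F8 | step 1 | (3R)-7-bromo-5-methoxy-3-methyl-2,3-dihydro-1,4-benzodioxin-2-one | Brc1cc(OC)c2O[C@H](C)C(=O)Oc2c1
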